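Readings and results are simulated for substances that don't exist; the scatter is artificial.

- In percent of both substrates charged, the east flask, the one you take over, last read 10% left-handed product and 39% left-handed substrate at 25.0 min; its right-handed product has not been read.

in all of them: left-handed substrate 11 mM; right-handed substrate 11 mM; free catalyst 0.3 mol%
- east: reagent 3 equiv; the very flask that is asked about, followed so far
- north-east: reagent 6 equiv; run made earlier
- flask: reagent 3.00 equiv

- east (time / min: left-handed product / %, left-handed substrate / %): 6.00: 1, 48; 15.0: 9, 43; 20.0: 10, 38; 25.0: 10, 39
- north-east (time / min: left-handed product / %, left-handed substrate / %): 8.00: 10, 41; 15.0: 15, 35; 40.0: 30, 24; 90.0: 39, 12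

(standard deviation of a reading: 1.5 percentage points)

- free catalyst is single-handed; left-handed substrate and right-handed substrate are mirror images of each other, charged as a racemate, each of them at the stated concentration
- what may be going on: free catalyst -> spent catalyst; reagent + free catalyst + left-handed substrate -> free catalyst + left-handed product; reagent + free catalyst + right-handed substrate -> free catalyst + right-handed product
- no earlier run changes the charge of free catalyst; that part of a forecast is a guess

- factor on the rate of making left-handed product when 30% of the left-handed substrate and right-handed substrate together are converted if reagent is charged twice over
- factor on the rate when 30% of the left-handed substrate and right-handed substrate together are converted if free catalyst is charged at 0.06 mol% instead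

- Each substrate molecule of either hand takes one reagent, so when you look at 30% conversion, the east flask holds 80.0% of its charged reagent, however the two hands split. With doubled reagent, that flask would hold 90.0% of its charge.
- Compare flasks at equal conversion, where the substrates stand alike. The equal-conversion factor is the ratio of [free catalyst] charged times the ratio of [reagent] present at that conversion, taking the same share of free catalyst as lost in both flasks. Treat it as the zero of your scale. Doubled reagent gives 2.25, and 0.06 mol% free catalyst gives 0.200.
- Leave the free catalyst charge alone: no earlier run changes it, so that part of any forecast is a guess.
- The forecast stands at 4 for doubled reagent, above 2.25, and at 0.05 for the small charge, below 0.200. Its grounds for the first: “Doubling gives reagent ×2.25 and surviving catalyst ×1.8, so about 4.”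

    free catalyst → spent catalyst (k = 4.20 × 10⁻⁵ s⁻¹)
    reagent + free catalyst + left-handed substrate → free catalyst + left-handed product (k = 180 M⁻² s⁻¹)
    reagent + free catalyst + right-handed substrate → free catalyst + right-handed product (k = 99.0 M⁻² s⁻¹)

- The simulation gives 2.40 for doubled reagent and 0.0986 for the small charge. In the east flask, free catalyst stands at 89.3% of its charge after 0.750 h, and 30% conversion comes at 0.790 h. Measured on your scale, the doubled-reagent flask lands at 1.07 times its equal-conversion factor, and the flask with 0.06 mol% free catalyst lands at 0.493 times its own.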